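**Strategy.** The pyrrole ring is traced back to a pyridazine ring and that to a 1,2,4,5-tetrazine. The route exploits the carbon run C2(CO2Me)–C3(henicosyl)–C4H–C5 of the pyrrole ring, which is the C3–C4–C5–C6 run of a 4-alkylpyridazine-3,6-diester. C2 and C5 derive from the two tetrazine carbons, while C3, C4 and the C21 chain are delivered together by a terminal alkyne. One inverse-electron-demand Diels–Alder reaction with loss of N2 forms the C2–C3 and C4–C5 bonds and closes the diazine ring. Its precursors are the symmetric tetrazine-3,6-diester and unbranched 1-tricosyne. Zinc-mediated ring contraction and removal of the surplus C5 carboxyl group finish the synthesis.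

Key step: step 3

Assumption: the tetrazine diester is purchased and handled under argon in dry solvent, because moisture hydrolyses it; THF or warm CH2Cl2 is included wherever the waxy long-chain compounds would otherwise not dissolve.

**Step 1**
Reactants: 1 1-docosanol
Product: 2 docosanal
Conditions: TEMPO (2,2,6,6-tetramethylpiperidin-1-oxyl, 10 mol %), PhI(OAc)2 (1.1 equiv), CH2Cl2, 30 °C
Reagents that add atoms: none
Why: TEMPO-catalysed alcohol oxidation through the oxoammonium ion, with PhI(OAc)2 as terminal oxidant, should stop at the aldehyde in the absence of water, and the saturated chain offers no other reactive site.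

**Step 2**
Reactants: 2 docosanal; 3 dimethyl (1-diazo-2-oxopropyl)phosphonate
Product: 6 1-tricosyne, via dimethyl (diazomethyl)phosphonate 4 (not isolated), via 1-diazotricos-1-ene 5 (not isolated)
Conditions: K2CO3 (2 equiv), MeOH/THF 1:1, 0 °C to 25 °C
Reagents that add atoms: none
Why: In this Ohira–Bestmann variant of the Seyferth–Gilbert homologation, methanolysis of 3 releases the anion of 4, which olefinates the aldehyde in a Horner–Wadsworth–Emmons manner to diazoalkene 5, and loss of N2 with a 1,2-hydrogen shift should then give the terminal alkyne under mild base that the chain tolerates.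

**Step 3**
Reactants: 6 1-tricosyne; 7 dimethyl 1,2,4,5-tetrazine-3,6-dicarboxylate
Product: 9 dimethyl 4-henicosylpyridazine-3,6-dicarboxylate, via bicyclic tetraaza adduct 8 (not isolated)
Conditions: 7 (1.5 equiv, added in two portions), dry 1,4-dioxane, 90 °C, argon, sealed vessel
Reagents that add atoms: none
Why: The electron-poor tetrazine 7 acts as a diene across C3 and C6 and adds to the C≡C bond of 6 in a concerted, LUMO(diene)-controlled [4+2] cycloaddition, the Carboni–Lindsey reaction (inverse-electron-demand Diels–Alder reaction of a tetrazine with an alkyne). The bicyclic adduct 8 should not persist, because retro-[4+2] loss of N2 is irreversible and gives the aromatic pyridazine 9 directly, with no oxidation step needed since the dienophile is an alkyne. The six-membered diazine ring is therefore closed by an intermolecular [4+2] cycloaddition that forms both new C–C bonds (tetrazine C3 to the internal alkyne carbon, tetrazine C6 to the terminal alkyne carbon), followed by cycloreversion. No stereocentre is created. The only selectivity needed is the position of the chain relative to the esters, and it is secured by the twofold symmetry of 7, since either orientation of the alkyne gives the same 4-alkyl-3,6-diester, while the saturated chain has no second π-bond or nucleophile that could consume the tetrazine. Heating is required because the alkyne is unactivated, and 7 is used in excess and in portions to offset its slow thermal decay.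

**Step 4**
Reactants: 9 dimethyl 4-henicosylpyridazine-3,6-dicarboxylate
Product: 12 dimethyl 3-henicosyl-1H-pyrrole-2,5-dicarboxylate, via 1,4-dihydropyridazine 10 (not isolated), via ring-opened amino imine 11 (not isolated)
Conditions: Zn dust (excess), AcOH/THF, 25 °C
Reagents that add atoms: none
Why: In this reductive ring contraction of a 1,2-diazine, zinc in acetic acid should reduce the electron-poor pyridazine to dihydro compound 10 and cleave its N–N bond to 11, whose amino group closes onto the imine carbon with loss of ammonia and aromatisation, so the four ring carbons, the chain and both esters pass unchanged into the pyrrole.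

**Step 5**
Reactants: 12 dimethyl 3-henicosyl-1H-pyrrole-2,5-dicarboxylate
Product: 14 4-henicosyl-5-(methoxycarbonyl)-1H-pyrrole-2-carboxylic acid, via lithium carboxylate 13 (not isolated)
Conditions: LiOH·H2O (1.2 equiv), THF/MeOH/H2O, 0 °C to 25 °C; then 1 M HCl
Reagents that add atoms: lithium hydroxide, [Li+].[OH-]
Why: In this site-selective saponification (acyl–oxygen cleavage by hydroxide), the ester at C5 is flanked only by C4–H and should be attacked faster than the ester at C2, which is shielded by the neighbouring C3 chain, and the carboxylate formed first deactivates the ring towards a second hydrolysis.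

**Step 6**
Reactants: 14 4-henicosyl-5-(methoxycarbonyl)-1H-pyrrole-2-carboxylic acid
Product: 15 methyl 3-henicosyl-1H-pyrrole-2-carboxylate
Conditions: Cu2O (10 mol %), 1,10-phenanthroline (20 mol %), NMP/quinoline 3:1, 170 °C, argon
Reagents that add atoms: none
Why: In this copper-catalysed protodecarboxylation of a heteroaromatic α-carboxylic acid, the copper carboxylate should lose CO2 to a C-bound copper species that the medium protonates, while the methyl ester is inert in the absence of water and nucleophiles.

**Compound list**

1 | 1-docosanol | CCCCCCCCCCCCCCCCCCCCCCO | starting material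
2 | docosanal | CCCCCCCCCCCCCCCCCCCCCC=O | intermediate
3 | dimethyl (1-diazo-2-oxopropyl)phosphonate | CC(=O)C(=[N+]=[N-])P(=O)(OC)OC | starting material
4 | dimethyl (diazomethyl)phosphonate, formed in the flask as its potassium salt | [N-]=[N+]=CP(=O)(OC)OC | intermediate (not isolated)
5 | 1-diazotricos-1-ene | CCCCCCCCCCCCCCCCCCCCCC=C=[N+]=[N-] | intermediate (not isolated)
6 | 1-tricosyne | CCCCCCCCCCCCCCCCCCCCCC#C | intermediate
7 | dimethyl 1,2,4,5-tetrazine-3,6-dicarboxylate | COC(=O)c1nnc(nn1)C(=O)OC | starting material
8 | dimethyl 7-henicosyl-2,3,5,6-tetraazabicyclo[2.2.2]octa-2,5,7-triene-1,4-dicarboxylate | CCCCCCCCCCCCCCCCCCCCCC1=CC2(C(=O)OC)N=NC1(C(=O)OC)N=N2 | intermediate (not isolated)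
9 | dimethyl 4-henicosylpyridazine-3,6-dicarboxylate | CCCCCCCCCCCCCCCCCCCCCc1cc(C(=O)OC)nnc1C(=O)OC | intermediate
10 | dimethyl 5-henicosyl-1,4-dihydropyridazine-3,6-dicarboxylate (one tautomer drawn) | CCCCCCCCCCCCCCCCCCCCCC1=C(C(=O)OC)NN=C(C(=O)OC)C1 | intermediate (not isolated)
11 | dimethyl (2Z)-2-amino-3-henicosyl-5-iminohex-2-enedioate | CCCCCCCCCCCCCCCCCCCCC/C(CC(=N)C(=O)OC)=C(/N)C(=O)OC | intermediate (not isolated)
12 | dimethyl 3-henicosyl-1H-pyrrole-2,5-dicarboxylate | CCCCCCCCCCCCCCCCCCCCCc1cc(C(=O)OC)[nH]c1C(=O)OC | intermediate
13 | lithium 4-henicosyl-5-(methoxycarbonyl)-1H-pyrrole-2-carboxylate | [Li+].CCCCCCCCCCCCCCCCCCCCCc1cc(C(=O)[O-])[nH]c1C(=O)OC | intermediate (not isolated)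
14 | 4-henicosyl-5-(methoxycarbonyl)-1H-pyrrole-2-carboxylic acid | CCCCCCCCCCCCCCCCCCCCCc1cc(C(=O)O)[nH]c1C(=O)OC | intermediate
15 | methyl 3-henicosyl-1H-pyrrole-2-carboxylate (no stereocentre) | CCCCCCCCCCCCCCCCCCCCCc1cc[nH]c1C(=O)OC | target

**Total step count:** 6
**Longest linear sequence:** 6 steps (1 → 2 → 6 → 9 → 12 → 14 → 15)

**Steps most likely to fail**

1. Step 3. The cycloaddition to an unactivated alkyne may be so slow that thermal and hydrolytic decay of the tetrazine outpaces it. The fallback sets out from docosanal 2 and comes back at pyridazine 9. Wittig reaction of 2 with the ylide made from (methoxymethyl)triphenylphosphonium chloride and KOtBu in THF at 0 °C should give the enol ether 1-methoxytricos-1-ene F1 as an E/Z mixture. This electron-rich alkene should add to 7 in dioxane at 25 °C and, after loss of N2, give dimethyl 4-henicosyl-5-methoxy-4,5-dihydropyridazine-3,6-dicarboxylate F2. Warming, if needed with a trace of acid, should eliminate methanol from F2 to give 9. Both alkene isomers converge because the stereocentres of F2 vanish on aromatisation.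

2. Step 5. Hydroxide may not distinguish the two ester groups well enough, or hydrolysis may run on to the diacid. The fallback sets out from pyridazine 9 and comes back at acid 14, moving the differentiation to the diazine stage. There the chain lies closer to its neighbouring ester (six-membered ring geometry), the esters hydrolyse at low temperature, and no acidic N–H interferes. LiOH·H2O (1 equiv) in THF/H2O at 0 °C, then 1 M HCl, should give 5-henicosyl-6-(methoxycarbonyl)pyridazine-3-carboxylic acid F3. Zn dust in AcOH/THF at 25 °C should then contract F3 directly to 14.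

3. Step 6. Loss of CO2 may stall below the temperature at which the pyrrole begins to degrade, or the hot basic medium may attack the remaining ester. The fallback sets out from acid 14 and comes back at target 15. Iodinative decarboxylation with I2, NaI and NaHCO3 in H2O/1,2-dichloroethane at 80 °C should give methyl 3-henicosyl-5-iodo-1H-pyrrole-2-carboxylate F4 by ipso substitution. Hydrogenolysis (H2, 10% Pd/C, NaOAc, MeOH/THF, 25 °C) should then remove the iodine to give 15.

**Further compounds**

F1 | step 3 | 1-methoxytricos-1-ene (E/Z mixture) | CCCCCCCCCCCCCCCCCCCCCC=COC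
F2 | step 3 | dimethyl 4-henicosyl-5-methoxy-4,5-dihydropyridazine-3,6-dicarboxylate (diastereomer mixture, racemic) | CCCCCCCCCCCCCCCCCCCCCC1C(OC)C(C(=O)OC)=NN=C1C(=O)OC
F3 | step 5 | 5-henicosyl-6-(methoxycarbonyl)pyridazine-3-carboxylic acid | CCCCCCCCCCCCCCCCCCCCCc1cc(C(=O)O)nnc1C(=O)OC
F4 | step 6 | methyl 3-henicosyl-5-iodo-1H-pyrrole-2-carboxylate | CCCCCCCCCCCCCCCCCCCCCc1cc(I)[nH]c1C(=O)OC
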